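## Retrosynthetic overview
1. Silyhermin B ⇒ tri-O-benzyl flavanone (neutral hydrogenolysis comes last) ⇒ 2'-hydroxychalcone. Ring C is closed last through its O1–C2 bond by a catalyst-controlled intramolecular oxa-Michael addition that sets C2 as (S).
2. Chalcone ⇒ Claisen–Schmidt union of 4,6-di-O-benzylphloroacetophenone and an enantiopure trans-dihydrobenzofuran-5-carbaldehyde.
3. Dihydrobenzofuran ⇒ the C3–C3a bond is cut back to an o-iodoaryl (R)-1-arylallyl ether. The forward step is a 5-exo aryl-radical closure, boron capture and oxidation, with C3 relayed from C2.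
4. Key disconnection: the O1–C2 ether bond ⇒ 3,4-dihydroxy-5-iodobenzaldehyde + a racemic 1-arylallyl tert-butyl carbonate. They are joined by an enantioconvergent iridium-catalysed O-allylation that sets C2 as (R).
5. Ring order: the dihydrofuran ring first (ether bond, then C–C closure), the pyranone ring C last. Starting materials are 5-iodovanillin, O-benzylvanillin and 2,4,6-trihydroxyacetophenone.

Assumption: the sense of induction written for the ligand in step 3 and for the thiourea in step 7 is taken by analogy. Both catalysts are sold in both (pseudo)enantiomeric forms, so an opposite sense is corrected by exchanging the antipode without changing the route.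

## Route

Step 1
Reactants: 1 5-iodovanillin (4-hydroxy-3-iodo-5-methoxybenzaldehyde)
Product: 2 3,4-dihydroxy-5-iodobenzaldehyde
Conditions: AlCl3 (1.2 equiv), pyridine (4.5 equiv), CH2Cl2, reflux, 24 h; then 2 M HCl
Reagents that add atoms: none
Why: Chelation-assisted demethylation of an o-hydroxyaryl methyl ether, in which aluminium binds the phenoxide and the neighbouring OMe so that chloride removes only this methyl group while the aldehyde and the aryl iodide are untouched.

Step 2
Reactants: 3 4-(benzyloxy)-3-methoxybenzaldehyde (O-benzylvanillin)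
Product: 5 rac-tert-butyl 1-[4-(benzyloxy)-3-methoxyphenyl]prop-2-en-1-yl carbonate, via bromomagnesium alkoxide 4 (not isolated)
Conditions: vinylMgBr (1.2 equiv), THF, 0 °C, 1 h; then Boc2O (1.3 equiv), 0 °C to rt; aq NH4Cl; Et3N-deactivated silica plug
Reagents that add atoms: vinylmagnesium bromide, C=C[Mg]Br; di-tert-butyl dicarbonate, CC(C)(C)OC(=O)OC(=O)OC(C)(C)C
Why: Grignard 1,2-addition to the aldehyde followed by O-acylation of the alkoxide in the same flask, giving the carbonate deliberately as a racemate because step 3 is enantioconvergent.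

Step 3
Reactants: 2 3,4-dihydroxy-5-iodobenzaldehyde (1.2 equiv); 5 rac-tert-butyl 1-[4-(benzyloxy)-3-methoxyphenyl]prop-2-en-1-yl carbonate
Product: 6 4-{[(1R)-1-[4-(benzyloxy)-3-methoxyphenyl]prop-2-en-1-yl]oxy}-3-hydroxy-5-iodobenzaldehyde
Conditions: [Ir(cod)Cl]2 (3 mol %), (R)-BINOL-derived 5H-dibenz[b,f]azepin-5-yl phosphoramidite (P,olefin ligand, 12 mol %), THF, 25 °C, no added base or acid
Reagents that add atoms: none
Why: Proposed new method: enantioconvergent, base-free O-allylation of an acidic phenol in the iridium/(phosphoramidite,olefin) manifold, in which monovalent iridium ionises both enantiomers of 5, the two (η3-1-arylallyl) complexes of trivalent iridium interconvert by η3–η1–η3 slippage at the CH2 terminus faster than a weak nucleophile attacks, loss of CO2 leaves tert-butoxide as the only base so that only the most acidic OH of 2 (para to CHO, ortho to iodine, about three pKa units below the 3-OH) is deprotonated, and this phenoxide, whose ortho and para carbons are all blocked against C-allylation and which is a poorer leaving group than the carbonate so that 6 is not re-ionised, attacks the benzylic allyl terminus from outside to form the O1–C2 bond and set the future C2 as (R); the closest known reaction types are the iridium–phosphoramidite allylic etherification of linear cinnamyl carbonates by alkali aryloxides (where racemic branched esters only undergo kinetic resolution) and the iridium/(P,olefin) enantioconvergent substitution of racemic branched allylic alcohols or carbonates by C, N, S and aliphatic O nucleophiles.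

Step 4
Reactants: 6 4-{[(1R)-1-[4-(benzyloxy)-3-methoxyphenyl]prop-2-en-1-yl]oxy}-3-hydroxy-5-iodobenzaldehyde
Product: 8 (2R,3S)-2-[4-(benzyloxy)-3-methoxyphenyl]-7-hydroxy-3-(hydroxymethyl)-2,3-dihydrobenzofuran-5-carbaldehyde, via catechol boronate 7 (not isolated)
Conditions: B2cat2 (3 equiv), DMF, blue LED (450 nm), 25 °C, 16 h; then NaBO3·4H2O (12 equiv), THF/H2O, 0 °C to rt
Reagents that add atoms: bis(catecholato)diboron, B1(Oc2ccccc2O1)B1Oc2ccccc2O1 (boron group of 7); sodium perborate, [Na+].[Na+].O[B-]1(O)OO[B-](O)(O)OO1 (oxygen of the CH2OH group)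
Why: Light-driven radical borylation of an aryl iodide coupled to a 5-exo-trig aryl-radical cyclisation (about 10^9 to 10^10 per second, far faster than direct aryl borylation), in which the Beckwith–Houk transition state with the C2 aryl group pseudo-equatorial places the new CH2 radical trans to it and so sets C3, the primary radical is captured by B2cat2, and perborate oxidation converts the CH2–B group into CH2OH without touching C3 or the aldehyde, whose only free OH is meta to it.

Step 5
Reactants: 9 2,4,6-trihydroxyacetophenone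
Product: 10 1-[2,4-bis(benzyloxy)-6-hydroxyphenyl]ethan-1-one
Conditions: BnBr (2.05 equiv), K2CO3 (2.2 equiv), DMF, 60 °C
Reagents that add atoms: benzyl bromide, BrCc1ccccc1
Why: Williamson etherification in which one ortho OH stays locked in a hydrogen bond to the acetyl group, so that only the para OH and the other ortho OH are benzylated.

Step 6
Reactants: 8 (2R,3S)-2-[4-(benzyloxy)-3-methoxyphenyl]-7-hydroxy-3-(hydroxymethyl)-2,3-dihydrobenzofuran-5-carbaldehyde; 10 1-[2,4-bis(benzyloxy)-6-hydroxyphenyl]ethan-1-one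
Product: 11 (E)-1-[2,4-bis(benzyloxy)-6-hydroxyphenyl]-3-{(2R,3S)-2-[4-(benzyloxy)-3-methoxyphenyl]-7-hydroxy-3-(hydroxymethyl)-2,3-dihydrobenzofuran-5-yl}prop-2-en-1-one
Conditions: KOH (8 equiv), EtOH/THF, rt, 36 h; then 1 M HCl to pH 5, 0 °C
Reagents that add atoms: none
Why: Claisen–Schmidt condensation (aldol addition then E1cB loss of water) giving the (E)-enone, tolerated because the free 7-OH is meta to the aldehyde and does not deactivate it, the O-benzyl group on the guaiacyl ring blocks quinone-methide opening of the dihydrofuran in base, and neither C2–H nor C3–H is acidic.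

Step 7
Reactants: 11 (E)-1-[2,4-bis(benzyloxy)-6-hydroxyphenyl]-3-{(2R,3S)-2-[4-(benzyloxy)-3-methoxyphenyl]-7-hydroxy-3-(hydroxymethyl)-2,3-dihydrobenzofuran-5-yl}prop-2-en-1-one
Product: 12 (2S)-5,7-bis(benzyloxy)-2-{(2R,3S)-2-[4-(benzyloxy)-3-methoxyphenyl]-7-hydroxy-3-(hydroxymethyl)-2,3-dihydrobenzofuran-5-yl}chroman-4-one
Conditions: quinidine-derived 9-epi-amino 3,5-(CF3)2C6H3-thiourea (15 mol %), toluene, 25 °C, 48–72 h; recovered 11 recycled
Reagents that add atoms: none
Why: Biomimetic 6-endo-trig intramolecular oxa-Michael addition under bifunctional cinchona–thiourea catalysis, in which the thiourea binds the enone carbonyl, the quinuclidine takes the 2'-OH proton, and the catalyst rather than the remote dihydrobenzofuran chooses the face of the β-carbon so that the O1–C2 bond forms with (2S) configuration, the run being stopped at the kinetic plateau before retro-addition erodes the ratio.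

Step 8
Reactants: 12 (2S)-5,7-bis(benzyloxy)-2-{(2R,3S)-2-[4-(benzyloxy)-3-methoxyphenyl]-7-hydroxy-3-(hydroxymethyl)-2,3-dihydrobenzofuran-5-yl}chroman-4-one
Product: 13 silyhermin B
Conditions: H2 (1 atm), Pd/C (10 wt %), THF/MeOH, rt, stopped after uptake of 3 equiv H2
Reagents that add atoms: none
Why: Hydrogenolysis of the three aryl benzyl ethers under neutral conditions, so that the liberated 5-hydroxyflavanone cannot racemise by base-induced ring opening and the slower-reacting cyclic benzylic C–O bonds and the aryl ketone are kept.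

## Compound list
1 | 5-iodovanillin (4-hydroxy-3-iodo-5-methoxybenzaldehyde) | COc1cc(C=O)cc(I)c1O | starting material
2 | 3,4-dihydroxy-5-iodobenzaldehyde | O=Cc1cc(O)c(O)c(I)c1 | intermediate
3 | 4-(benzyloxy)-3-methoxybenzaldehyde (O-benzylvanillin) | COc1cc(C=O)ccc1OCc1ccccc1 | starting material
4 | bromomagnesium 1-[4-(benzyloxy)-3-methoxyphenyl]prop-2-en-1-olate (racemic, not isolated) | C=CC(O[Mg]Br)c1ccc(OCc2ccccc2)c(OC)c1 | intermediate
5 | rac-tert-butyl 1-[4-(benzyloxy)-3-methoxyphenyl]prop-2-en-1-yl carbonate | C=CC(OC(=O)OC(C)(C)C)c1ccc(OCc2ccccc2)c(OC)c1 | intermediate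
6 | 4-{[(1R)-1-[4-(benzyloxy)-3-methoxyphenyl]prop-2-en-1-yl]oxy}-3-hydroxy-5-iodobenzaldehyde | C=C[C@@H](Oc1c(O)cc(C=O)cc1I)c1ccc(OCc2ccccc2)c(OC)c1 | intermediate
7 | (2R,3R)-3-[(1,3,2-benzodioxaborol-2-yl)methyl]-2-[4-(benzyloxy)-3-methoxyphenyl]-7-hydroxy-2,3-dihydrobenzofuran-5-carbaldehyde (trans, not isolated) | COc1cc([C@@H]2Oc3c(O)cc(C=O)cc3[C@H]2CB4Oc5ccccc5O4)ccc1OCc1ccccc1 | intermediate
8 | (2R,3S)-2-[4-(benzyloxy)-3-methoxyphenyl]-7-hydroxy-3-(hydroxymethyl)-2,3-dihydrobenzofuran-5-carbaldehyde (trans) | COc1cc([C@@H]2Oc3c(O)cc(C=O)cc3[C@H]2CO)ccc1OCc1ccccc1 | intermediate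
9 | 2,4,6-trihydroxyacetophenone | CC(=O)c1c(O)cc(O)cc1O | starting material
10 | 1-[2,4-bis(benzyloxy)-6-hydroxyphenyl]ethan-1-one | CC(=O)c1c(O)cc(OCc2ccccc2)cc1OCc1ccccc1 | intermediate
11 | (E)-1-[2,4-bis(benzyloxy)-6-hydroxyphenyl]-3-{(2R,3S)-2-[4-(benzyloxy)-3-methoxyphenyl]-7-hydroxy-3-(hydroxymethyl)-2,3-dihydrobenzofuran-5-yl}prop-2-en-1-one | COc1cc([C@@H]2Oc3c(O)cc(/C=C/C(=O)c4c(O)cc(OCc5ccccc5)cc4OCc4ccccc4)cc3[C@H]2CO)ccc1OCc1ccccc1 | intermediate
12 | (2S)-5,7-bis(benzyloxy)-2-{(2R,3S)-2-[4-(benzyloxy)-3-methoxyphenyl]-7-hydroxy-3-(hydroxymethyl)-2,3-dihydrobenzofuran-5-yl}chroman-4-one | COc1cc([C@@H]2Oc3c(O)cc([C@@H]4CC(=O)c5c(OCc6ccccc6)cc(OCc6ccccc6)cc5O4)cc3[C@H]2CO)ccc1OCc1ccccc1 | intermediate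
13 | silyhermin B, (2S)-5,7-dihydroxy-2-[(2R,3S)-7-hydroxy-2-(4-hydroxy-3-methoxyphenyl)-3-(hydroxymethyl)-2,3-dihydrobenzofuran-5-yl]chroman-4-one | COc1cc([C@@H]2Oc3c(O)cc([C@@H]4CC(=O)c5c(O)cc(O)cc5O4)cc3[C@H]2CO)ccc1O | target

## Step count
Total step count: 8.
Longest linear sequence: 6 steps (3 → 5 → 6 → 8 → 11 → 12 → 13, that is steps 2, 3, 4, 6, 7 and 8).

## The three steps most likely to fail

**Step 3 (the proposed new method).**
- Risks: slow attack by a hindered, weakly nucleophilic phenoxide; leakage to the linear cinnamyl ether; incomplete enantioconvergence; some 3-O-allylation.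
- The fallback is known chemistry. It sets out from 3 and 2 and comes back at 6.
- It gives up the racemic branched electrophile for an achiral linear one and a preformed aryloxide, so the stereocentre comes from enantioface-selective substitution instead of enantioconvergence.
- Horner–Wadsworth–Emmons olefination of 3 (triethyl phosphonoacetate, NaH, THF) gives ethyl (E)-3-[4-(benzyloxy)-3-methoxyphenyl]prop-2-enoate F1.
- Reduction of this ester (iBu2AlH, CH2Cl2, −78 °C) gives (E)-3-[4-(benzyloxy)-3-methoxyphenyl]prop-2-en-1-ol F2.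
- Acylation (ClCO2Me, pyridine) gives (E)-3-[4-(benzyloxy)-3-methoxyphenyl]prop-2-en-1-yl methyl carbonate F3.
- Separately, 2 and NaH (1.0 equiv) give sodium 4-formyl-2-hydroxy-6-iodophenolate F4.
- F3 and F4 are then coupled in THF at 25–50 °C. The catalyst is [Ir(cod)Cl]2 and the binaphthol-derived N,N-bis(1-phenylethyl)phosphoramidite, cyclometalated beforehand with propylamine.
- This is the established branched- and enantioselective allylic etherification of cinnamyl carbonates by alkali aryloxides. It delivers 6 at the price of three more steps.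

**Step 4.**
- Risks: the benzylic and allylic aryl ether 6 may be ionised by the boron halide formed in the chain, and the trans:cis ratio may be modest.
- The fallback sets out from 6 and comes back at 8.
- It replaces boron capture by direct C–O capture with a persistent radical under strictly neutral tin-hydride conditions.
- Slow addition of Bu3SnH to 6 and TEMPO in toluene at 70 °C performs the 5-exo aryl-radical cyclisation.
- The product is (2R,3S)-2-[4-(benzyloxy)-3-methoxyphenyl]-7-hydroxy-3-{[(2,2,6,6-tetramethylpiperidin-1-yl)oxy]methyl}-2,3-dihydrobenzofuran-5-carbaldehyde F5.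
- The cis isomer is removed by chromatography at this stage.
- Reductive N–O cleavage (Zn, AcOH/THF/H2O, 60 °C) then gives 8. This costs one more step.

**Step 7.**
- Risks: the oxa-Michael addition is reversible, face selectivity may be modest on a 6'-alkoxychalcone, and the free OH groups compete for the thiourea.
- The fallback sets out from 11 and comes back at 12.
- It gives up catalyst-controlled ring closure for unselective closure followed by a reagent-controlled kinetic resolution.
- NaOAc in refluxing EtOH closes 11 to a roughly 1:1 mixture of 12 and (2R)-5,7-bis(benzyloxy)-2-{(2R,3S)-2-[4-(benzyloxy)-3-methoxyphenyl]-7-hydroxy-3-(hydroxymethyl)-2,3-dihydrobenzofuran-5-yl}chroman-4-one F6.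
- Asymmetric transfer hydrogenation of the mixture (RuCl(p-cymene)[(R,R)-TsDPEN], HCO2H/Et3N, EtOAc, rt) reduces only the (2R)-ketone.
- That reduction gives the cis alcohol (2R,4R)-5,7-bis(benzyloxy)-2-{(2R,3S)-2-[4-(benzyloxy)-3-methoxyphenyl]-7-hydroxy-3-(hydroxymethyl)-2,3-dihydrobenzofuran-5-yl}chroman-4-ol F7.
- The untouched ketone 12 is separated from the alcohol by ordinary chromatography. The maximum yield is 50 % per pass.

## Further compounds
F1 | step 3 | ethyl (E)-3-[4-(benzyloxy)-3-methoxyphenyl]prop-2-enoate | CCOC(=O)/C=C/c1ccc(OCc2ccccc2)c(OC)c1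
F2 | step 3 | (E)-3-[4-(benzyloxy)-3-methoxyphenyl]prop-2-en-1-ol | OC/C=C/c1ccc(OCc2ccccc2)c(OC)c1
F3 | step 3 | (E)-3-[4-(benzyloxy)-3-methoxyphenyl]prop-2-en-1-yl methyl carbonate | COC(=O)OC/C=C/c1ccc(OCc2ccccc2)c(OC)c1
F4 | step 3 | sodium 4-formyl-2-hydroxy-6-iodophenolate | [Na+].[O-]c1c(O)cc(C=O)cc1I
F5 | step 4 | (2R,3S)-2-[4-(benzyloxy)-3-methoxyphenyl]-7-hydroxy-3-{[(2,2,6,6-tetramethylpiperidin-1-yl)oxy]methyl}-2,3-dihydrobenzofuran-5-carbaldehyde | COc1cc([C@@H]2Oc3c(O)cc(C=O)cc3[C@H]2CON4C(C)(C)CCCC4(C)C)ccc1OCc1ccccc1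
F6 | step 7 | (2R)-5,7-bis(benzyloxy)-2-{(2R,3S)-2-[4-(benzyloxy)-3-methoxyphenyl]-7-hydroxy-3-(hydroxymethyl)-2,3-dihydrobenzofuran-5-yl}chroman-4-one | COc1cc([C@@H]2Oc3c(O)cc([C@H]4CC(=O)c5c(OCc6ccccc6)cc(OCc6ccccc6)cc5O4)cc3[C@H]2CO)ccc1OCc1ccccc1
F7 | step 7 | (2R,4R)-5,7-bis(benzyloxy)-2-{(2R,3S)-2-[4-(benzyloxy)-3-methoxyphenyl]-7-hydroxy-3-(hydroxymethyl)-2,3-dihydrobenzofuran-5-yl}chroman-4-ol | COc1cc([C@@H]2Oc3c(O)cc([C@H]4C[C@@H](O)c5c(OCc6ccccc6)cc(OCc6ccccc6)cc5O4)cc3[C@H]2CO)ccc1OCc1ccccc1
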